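We decide to watch one fork and let the rest of the flask serve it: substrate gives intermediate B, which either meets partner and becomes side product A or passes through intermediate C to side product B.

| setting | dusk | summer | flask |
|---|---|---|---|
| substrate | 0.20 M | 0.20 M | 0.20 M |
| partner | 0.84 M | 1.3 M | 0.600 M |
| remark | run made earlier | run made earlier |  |
| time |  |  | 20 min |

| run | time / min | side product A / % | intermediate B / % | side product B / % | target / % | isomer of the product / % | substrate / % |
|---|---|---|---|---|---|---|---|
| dusk | 1.00 | 1.4 | 6.3 | 0.2 | 2.1 | 0 | 81.4 |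
| dusk | 3.00 | 9.4 | 8.1 | 1.0 | 6.1 | 0 | 55.5 |
| dusk | 6.00 | 21.7 | 6.1 | 4.2 | 13.2 | 0.5 | 39.3 |
| dusk | 8.00 | 25.3 | 3.7 | 3.4 | 12.9 | 4.5 | 29.9 |
| dusk | 12.0 | 32.3 | 3.9 | 8.1 | 14.7 | 9.9 | 19.2 |
| dusk | 15.0 | 37.9 | 1.2 | 10.3 | 14.6 | 12.4 | 15.5 |
| dusk | 20.0 | 41.7 | 1.3 | 12.4 | 11.0 | 18.3 | 8.8 |
| summer | 1.00 | 3.5 | 4.3 | 0 | 2.6 | 0 | 75.6 |
| summer | 3.00 | 12.4 | 3.6 | 1.4 | 15.1 | 1.6 | 46.5 |
| summer | 6.00 | 22.3 | 3.9 | 2.0 | 20.8 | 2.6 | 28.4 |
| summer | 8.00 | 25.9 | 1.4 | 4.9 | 24.5 | 9.8 | 19.5 |
| summer | 12.0 | 31.8 | 1.9 | 6.5 | 19.8 | 17.1 | 13.7 |
| summer | 15.0 | 35.7 | 2.5 | 6.7 | 20.8 | 23.7 | 8.7 |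
| summer | 20.0 | 36.9 | 0.8 | 8.0 | 16.1 | 30.6 | 4.8 |

(readings scatter by 1 percentage point)

- percent here means substrate units held: one idle adduct counts as two
- what is said of target includes idle adduct
- steps under discussion: substrate + partner <-> intermediate A; partner + intermediate A -> target; substrate -> intermediate B; intermediate B -> intermediate C; partner + intermediate B -> side product A; intermediate C -> side product B; substrate + target <-> idle adduct; target <-> isomer of the product
- in an amount of target, one idle adduct counts as one target
- a reading or a percentage of substrate is of its free form alone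

* the species in which most of what was charged as substrate, at 20 min sits (target / side product A / intermediate B / side product B / substrate / isomer of the product)
* the largest share itself, whichever of these holds it, in percent of the substrate charged

On the ladder of times, intermediate B comes up early: in the dusk run it reads 8.1% at 3.00 min and is down to 1.3% at 20.0 min. The half-life of substrate, averaged over the dusk run, reads 5.70 min; taking it over as an estimate, the flask's 20 min spans about 3.51 half-lives. Last to show in the dusk run is the isomer of the product, which reads 0% at 3.00 min and 18.3% at 20.0 min.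

So we read the fork at the last reading, where intermediate B stands at 1.3% at dusk and 0.8% in summer. The ratio of side product A to side product B at that reading, divided by the partner charged, is 4.00 M⁻¹ at dusk and 3.55 M⁻¹ in summer. Their mean 3.78 M⁻¹ we call ρ, the fork's selectivity factor per molar partner.

For the flask at 0.600 M we expect a ratio of 2.27, which keeps side product A ahead of side product B. At the last reading the isomer stands lower at dusk than in summer, with less partner, so we commit to side product A. The forecast, taking the ratio as 2.3, concludes “Side product A holds the most”: side product A, 43%.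

The flask holds side product A at 42.6% and side product B at 19.6%, so ρ reads 3.63 M⁻¹ there.

    substrate + partner ⇌ intermediate A (K = 0.330 M⁻¹, k = 0.170 M⁻¹ min⁻¹)
    partner + intermediate A → target (k = 0.400 M⁻¹ min⁻¹)
    substrate → intermediate B (k = 0.0940 min⁻¹)
    intermediate B → intermediate C (k = 0.170 min⁻¹)
    partner + intermediate B → side product A (k = 0.650 M⁻¹ min⁻¹)
    intermediate C → side product B (k = 0.270 min⁻¹)
    substrate + target ⇌ idle adduct, settled at all times (K = 13.0 M⁻¹)
    target ⇌ isomer of the product (K = 6.10, k = 0.140 min⁻¹)

Just after the start, intermediate B in this flask goes 2.3 times as fast into side product A as into intermediate C, the comparison that ρ times the charge estimated. In the neighbour flask read at 12.0 min, side product A over side product B plus intermediate C is 1.99, and ρ times the mean of partner charged and partner left gives 2.02.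

Readings and results come from a simulation for substances that don't exist.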